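A direct plan would carry a citronellal-derived open chain through aminoxylation, epoxide-to-allylic-alcohol transposition and a boron anti-aldol to the C5,C6-dialdehyde ester A1, close the ten-membered ring and the lactone together by a samarium diiodide pinacol coupling to A2, then methylenate the lactone, epoxidise, acylate twice and oxidise C9.
Its weakest step would be the pinacol macrocyclisation: it closes a strained ten-membered ring against oligomerisation and sets C5 and C6 at once, with only acyclic Felkin arguments on a mobile chain and an epimerisable, β-silyloxy α-branched aldehyde as substrate.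
The second would be the run-up: about nine operations of protecting-group and oxidation-level traffic would be spent on an eight-carbon aldehyde with two stereocentres and one tertiary carbinol before any ring exists.
The third would be the Mannich methylenation of the lactone with lithium diisopropylamide on the finished bicycle: three operations for one carbon, on late material whose β-silyloxy and translactonisable neighbours invite elimination and acyl shift.

Plan of the new route (target numbering throughout: ring C1–C10, lactone carbons C11–C13).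
The α-acyloxy ketone C8(OAng)–C9(=O) is read as the hydrolysed form of an enol ester/enol ether C8=C9; with C10–C1 and the C2=C3 alkene (the epoxide precursor) this is a 1,5-diene lying across the ten-membered ring. The retrosynthesis therefore cuts C1–C10 and reconnects the transannular pair C3···C8 to a cyclohexane (C3–C8) that holds C4–C7 on a chair.
Forward, a quinone monoketal is elaborated in eight steps to the 1,2-dialkenylcyclohexanol 15; an anionic oxy-Cope rearrangement enlarges the six- to the ten-membered ring, and the alkoxide oxygen that drives it is acylated to become the C8 angelate oxygen.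
Rings arise in the order cyclohexane template → ten-membered carbocycle (by enlargement, not closure) → epoxide → lactone.
No macrocyclisation occurs: C10, the E-alkene and C8 follow from one chair transition state and the planar-chiral enol it leaves, and C4–C7 come from additions to a rigid enone. The α-methylene lactone comes from MnO2 oxidation of an allylic 1,4-diol, so no lactone enolate is needed.

Key step: step 13

Remark 1: the chiral diene–rhodium catalyst of step 4 is assumed to show the facial preference known for cyclohex-2-enone; the ligand enantiomer is chosen to give (5R)-6.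
Remark 2: commercial ethyl prop-1-enyl ether is Z-rich; the Z isomer 13 is used, and it is assumed to be the isomer that is metalated at the oxygen-bearing carbon in step 11.
Remark 3: the mixed anhydride 17 is assumed to keep as a dry toluene solution at −20 °C between steps 13 and 18; any disproportionation to angelic anhydride would transfer the same acyl group.

Step 1
Reactants: 1 4-methoxy-2-methylphenol
Product: 2 4,4-dimethoxy-2-methylcyclohexa-2,5-dien-1-one
Conditions: PhI(OAc)2 (1.1 equiv), MeOH, 0 °C
Reagents that add atoms: methanol CO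
Why: Oxidative dearomatisation of a 4-alkoxyphenol by hypervalent (trivalent) iodine in methanol gives the quinone monoketal, whose two enone halves (C6=C7 unsubstituted, C3=C4 methylated) are differentiated for all that follows.

Step 2
Reactants: 3 2-bromoprop-2-en-1-ol
Product: 4 1-{[(2-bromoprop-2-en-1-yl)oxy]methyl}-4-methoxybenzene
Conditions: NaH, 4-MeOC6H4CH2Cl, Bu4NI (cat.), THF, 0 °C → rt
Reagents that add atoms: 4-methoxybenzyl chloride COc1ccc(CCl)cc1
Why: Williamson etherification protects the future C12 oxygen as a PMB ether, the one group of the route that is later removed oxidatively under neutral conditions.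

Step 3
Reactants: 4 1-{[(2-bromoprop-2-en-1-yl)oxy]methyl}-4-methoxybenzene
Product: 5 2-{3-[(4-methoxybenzyl)oxy]prop-1-en-2-yl}-4,4,5,5-tetramethyl-1,3,2-dioxaborolane
Conditions: t-BuLi (2.1 equiv), Et2O, −78 °C; then i-PrOBpin, −78 °C → rt
Reagents that add atoms: 2-isopropoxy-4,4,5,5-tetramethyl-1,3,2-dioxaborolane CC(C)OB1OC(C)(C)C(C)(C)O1
Why: Bromine–lithium exchange and borylation of the alkenyllithium give the 1,1-disubstituted alkenylboronate that carries C11, C12 and C13.

Step 4
Reactants: 2 4,4-dimethoxy-2-methylcyclohexa-2,5-dien-1-one; 5 2-{3-[(4-methoxybenzyl)oxy]prop-1-en-2-yl}-4,4,5,5-tetramethyl-1,3,2-dioxaborolane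
Product: 6 (5R)-4,4-dimethoxy-5-{3-[(4-methoxybenzyl)oxy]prop-1-en-2-yl}-2-methylcyclohex-2-en-1-one (C5 of this name is C7 of the target)
Conditions: 5 (1.5 equiv), [RhCl(C2H4)2]2 (1.5 mol %), (R,R)-2,5-diphenylbicyclo[2.2.2]octa-2,5-diene (3.3 mol %), KOH (0.5 equiv), 1,4-dioxane/H2O (10:1), 40 °C
Reagents that add atoms: none
Why: Hayashi–Miyaura asymmetric 1,4-addition, in which the alkenyl group on monovalent rhodium adds only to the unsubstituted C6=C7 enone (the C3=C4 enone is α-methylated and flanked by the ketal) and the chiral diene selects the enone face, so C7 is set by the catalyst.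

Step 5
Reactants: 6 (5R)-4,4-dimethoxy-5-{3-[(4-methoxybenzyl)oxy]prop-1-en-2-yl}-2-methylcyclohex-2-en-1-one
Product: 7 C3–C4 epoxy ketone (epoxide oxygen trans to the C7 side chain)
Conditions: t-BuOOH (2 equiv), DBU (1.2 equiv), CH2Cl2, 0 °C → rt
Reagents that add atoms: tert-butyl hydroperoxide CC(C)(C)OO
Why: Weitz–Scheffer nucleophilic epoxidation, in which the peroxide anion adds to C3 on the face anti to the C7 side chain (the known preference of 5-substituted cyclohexenones) and the enolate closes on the same face, so the C4–O bond of the target is set trans to the C7 substituent.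

Step 6
Reactants: 7 C3–C4 epoxy ketone
Product: 8 C6-hydroxy epoxy ketone (C6 hydroxyl trans to the C7 side chain and cis to the epoxide oxygen)
Conditions: KN(SiMe3)2 (1.1 equiv), THF, −78 °C; then 3-phenyl-2-(phenylsulfonyl)oxaziridine (1.3 equiv), −78 °C; sat. aq. NH4Cl
Reagents that add atoms: 3-phenyl-2-(phenylsulfonyl)oxaziridine O=S(=O)(N1OC1c1ccccc1)c1ccccc1
Why: Enolate hydroxylation with an N-sulfonyloxaziridine; only C6 can be enolised (C4 is quaternary) and the oxidant approaches anti to the adjacent C7 side chain, which gives the trans C6–O/C7–C relationship of the lactone.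

Step 7
Reactants: 8 C6-hydroxy epoxy ketone
Product: 9 epoxy C5,C6-diol (C5 hydroxyl trans to the C6 hydroxyl and to the epoxide oxygen)
Conditions: Me4NBH(OAc)3 (5 equiv), MeCN/AcOH (4:1), −30 °C
Reagents that add atoms: none
Why: Saksena–Evans hydroxyl-directed reduction, in which hydride is delivered to C5 from the boron bound to O6 and therefore on the face of O6 (the face that an external hydride would avoid), so the C5 hydroxyl forms anti to O6.

Step 8
Reactants: 9 epoxy C5,C6-diol
Product: 10 all-trans C3-vinyl C4,C5,C6-triol dimethyl ketal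
Conditions: CH2=CHMgBr (5 equiv), CuI (10 mol %), THF, −20 °C → rt; sat. aq. NH4Cl
Reagents that add atoms: vinylmagnesium bromide C=C[Mg]Br
Why: Copper-catalysed Grignard opening of the trisubstituted epoxide by SN2 attack at the secondary C3 (C4 is tertiary) with inversion, so the vinyl group (future C2 and C1) enters anti to O4 and cis to the C7 side chain and the all-equatorial array C3–C7 results.

Step 9
Reactants: 10 all-trans C3-vinyl C4,C5,C6-triol dimethyl ketal
Product: 11 4,5,6-tris(triethylsilyl) ether of 10
Conditions: Et3SiOTf (4 equiv), 2,6-lutidine (6 equiv), CH2Cl2, −78 → 0 °C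
Reagents that add atoms: triethylsilyl trifluoromethanesulfonate CC[Si](CC)(CC)OS(=O)(=O)C(F)(F)F
Why: Silyl triflate silylation caps the tertiary C4 and the secondary C5 and C6 hydroxyls, so that O8 will be the only alkoxide in the key step and the β-oxy ketone to come cannot undergo retro-aldol cleavage.

Step 10
Reactants: 11 4,5,6-tris(triethylsilyl) ether of 10
Product: 12 C8 ketone (2-vinyl-6-alkenyl-3,4,5-tris(triethylsilyloxy)-3-methylcyclohexanone)
Conditions: pyridinium 4-toluenesulfonate (0.2 equiv), acetone/H2O (10:1), rt
Reagents that add atoms: water O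
Why: Acid-catalysed hydrolysis of the dimethyl ketal in wet acetone through the C8 oxocarbenium ion, which the weak pyridinium acid should bring about well before the hindered secondary and tertiary triethylsilyl ethers or the PMB ether are touched and without enolising the new ketone toward C3 or C7.

Step 11
Reactants: 12 C8 ketone; 13 (Z)-1-ethoxyprop-1-ene
Product: 15 C8 tertiary carbinol carrying the (Z)-1-ethoxyprop-1-enyl group (C9 and C10 with its methyl) trans to the C3 vinyl group, via lithium reagent 14 (not isolated)
Conditions: 13 (3 equiv), t-BuLi (2.8 equiv), THF, −78 → −10 °C; then CeCl3 (3 equiv), −78 °C; then 12, −78 °C; sat. aq. NH4Cl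
Reagents that add atoms: none
Why: 1,2-Addition of an α-alkoxyalkenyl (acyl anion equivalent) organometallic, made by α-lithiation of the enol ether and rendered non-basic by CeCl3; the axial face of C8 is blocked by the axial C4 methyl group, so attack is equatorial and the alkenyl group ends diequatorial-trans to the C3 vinyl group with the C8 hydroxyl axial.

Step 12
Reactants: 16 angelic acid
Product: 17 angelic 2,4,6-trichlorobenzoic anhydride (used as a filtered toluene stock solution)
Conditions: 2,4,6-Cl3C6H2COCl (1.0 equiv), Et3N (1.05 equiv), toluene, 0 °C → rt; filtered under argon, kept at −20 °C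
Reagents that add atoms: 2,4,6-trichlorobenzoyl chloride O=C(Cl)c1c(Cl)cc(Cl)cc1Cl
Why: Yamaguchi mixed-anhydride formation, in which the triethylammonium angelate attacks the acid chloride without any nucleophilic catalyst, so the Z double bond is kept and the two ortho chlorines later steer nucleophiles to the angeloyl carbonyl.

Step 13
Reactants: 15 C8 tertiary carbinol; 17 angelic 2,4,6-trichlorobenzoic anhydride
Product: 19 (2E,8E)-ten-membered enol angelate (C8 OAng; C9 OEt; O4–O6 triethylsilyl; O12 PMB), via potassium enolate 18 (not isolated)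
Conditions: 15, KH (1.5 equiv), 18-crown-6 (1.5 equiv), THF, 0 → 40 °C; then 17 (3 equiv, toluene solution), −78 → −40 °C; sat. aq. NH4Cl
Reagents that add atoms: none
Why: The potassium alkoxide at C8 undergoes an anionic oxy-Cope ([3,3]-sigmatropic) rearrangement of the 1,5-diene C10=C9–C8–C3–C2=C1, forming C1–C10 and breaking C3–C8, and the resulting potassium enolate 18 (O–C8=C9–OEt) attacks the unhindered angeloyl carbonyl of anhydride 17 through oxygen, so the oxygen that drove the rearrangement becomes the C8 ester oxygen. The closest known reaction type is the anionic oxy-Cope ring enlargement of trans-1,2-dialkenylcyclohexanols to (E)-cyclodec-5-enones with trapping of the enolate, including α-alkoxyalkenyl cases. The ten-membered ring is not closed by cyclisation: it arises by a four-carbon ring enlargement through a six-membered chair transition state fused to the cyclohexane chair (both alkenyl groups equatorial, O8 axial), and the strain of the medium ring is paid for by the change from alkoxide to delocalised enolate. C10 is controlled by the Z enol ether geometry (methyl trans to C8, hence equatorial in the chair, which should give the 10S methyl), the E geometry of C2=C3 by the equatorial C4 ring bond, and the E enolate (C7 trans to C10) with one planar chirality by the same chair, which later fixes C8. The step needs a chair and not a boat (secured by the trans-diequatorial alkenyl groups), a single alkoxide (secured by silylation of O4–O6; the axial O8 is remote from the equatorial silyloxy groups, which disfavours silyl transfer) and O- rather than C-acylation (secured by the tetrasubstituted potassium enolate and the hard anhydride). It also needs the shift to run through the C3 vinyl group and not through the C7 alkenyl group, which is likewise trans to the C8 alkenyl group: the chair of that competing shift would force the C12 methylene branch on C11 to eclipse the C7–C6 bond next to the C6 silyl ether (allylic 1,2-strain), whereas the vinyl group carries only hydrogen on C2.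

Step 14
Reactants: 19 (2E,8E)-ten-membered enol angelate
Product: 21 8-angeloyloxy-9-oxo-4,5,6-triol with E-C2=C3 and the O12 PMB ether, via silylated ketone 20 (not isolated)
Conditions: 0.5 M aq. (CO2H)2, THF, 0 °C; then HF·pyridine, pyridine, THF, 0 °C → rt
Reagents that add atoms: water O
Why: Enol ether hydrolysis, in which the ethoxy-substituted alkene is protonated at C8 from the only open, peripheral face of the E-configured tetrasubstituted C8=C9 bond (its inner face looks at C2=C3 across the ring), which should give the 8S ester, and the C9 oxocarbenium ion is hydrolysed to the ketone; buffered fluoride then removes the three triethylsilyl groups and leaves the PMB ether.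

Step 15
Reactants: 21 8-angeloyloxy-9-oxo-4,5,6-triol
Product: 22 (2S,3R)-2,3-epoxide of 21
Conditions: VO(acac)2 (10 mol %), t-BuOOH (1.5 equiv), CH2Cl2, 0 °C → rt
Reagents that add atoms: tert-butyl hydroperoxide CC(C)(C)OO
Why: Vanadium-catalysed hydroxyl-directed epoxidation of the tertiary allylic alcohol, in which the C4 vanadate delivers oxygen to the peripheral C2=C3 face in the ring conformer that has O4 close to the alkene plane on the C2 side and the C4–C5 ring bond perpendicular to it, which should give the trans 2S,3R epoxide; the C11=C13 alkene (only the slower homoallylic C6 hydroxyl, allylic oxygen protected) and the electron-poor angelate are left alone.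

Step 16
Reactants: 22 (2S,3R)-2,3-epoxide of 21
Product: 23 epoxy 4,5,6,12-tetraol
Conditions: DDQ (1.5 equiv), CH2Cl2/pH 7 buffer (10:1), 0 °C → rt
Reagents that add atoms: none
Why: Oxidative PMB cleavage (hydride abstraction from the electron-rich benzylic position, hydrolysis of the oxocarbenium ion) frees the allylic C12 hydroxyl under neutral, wet conditions that should spare the epoxy alcohol and the α-acyloxy ketone.

Step 17
Reactants: 23 epoxy 4,5,6,12-tetraol
Product: 24 5-O-desangeloyl target (epoxy α-methylene 12,6-lactone with free C4 and C5 hydroxyls)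
Conditions: MnO2 (activated, 30 equiv), CH2Cl2, rt
Reagents that add atoms: none
Why: Oxidative lactonisation of the 2-methylene-1,4-diol, in which tetravalent manganese oxidises only the allylic primary alcohol to the enal, the C6 hydroxyl closes the five-membered lactol (favoured over the six-membered lactol from O5) and the allylic lactol is oxidised further, so the lactone and its exocyclic methylene appear without enolate chemistry.

Step 18
Reactants: 24 5-O-desangeloyl target; 17 angelic 2,4,6-trichlorobenzoic anhydride
Product: 25 CNP0320279.1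
Conditions: 17 (6 equiv, toluene solution), Et3N (6 equiv), toluene, 70 °C
Reagents that add atoms: none
Why: Yamaguchi esterification with the preformed mixed anhydride and no nucleophilic catalyst should acylate the only secondary hydroxyl (C5) without Z-to-E isomerisation, the tertiary C4 hydroxyl being too hindered to react.

Compound list
1 | 4-methoxy-2-methylphenol | COc1ccc(O)c(C)c1 | starting material
2 | 4,4-dimethoxy-2-methylcyclohexa-2,5-dien-1-one | COC1(OC)C=CC(=O)C(C)=C1 | intermediate
3 | 2-bromoprop-2-en-1-ol | OCC(Br)=C | starting material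
4 | 1-{[(2-bromoprop-2-en-1-yl)oxy]methyl}-4-methoxybenzene | C=C(Br)COCc1ccc(OC)cc1 | intermediate
5 | 2-{3-[(4-methoxybenzyl)oxy]prop-1-en-2-yl}-4,4,5,5-tetramethyl-1,3,2-dioxaborolane | C=C(COCc1ccc(OC)cc1)B2OC(C)(C)C(C)(C)O2 | intermediate
6 | (5R)-4,4-dimethoxy-5-{3-[(4-methoxybenzyl)oxy]prop-1-en-2-yl}-2-methylcyclohex-2-en-1-one | COC1(OC)C=C(C)C(=O)C[C@@H]1C(=C)COCc2ccc(OC)cc2 | intermediate
7 | C3–C4 epoxide of 6, epoxide oxygen trans to the C7 side chain | COC1(OC)[C@H]2O[C@@]2(C)C(=O)C[C@@H]1C(=C)COCc3ccc(OC)cc3 | intermediate
8 | C6-hydroxy derivative of 7, hydroxyl trans to the C7 side chain | COC1(OC)[C@H]2O[C@@]2(C)C(=O)[C@@H](O)[C@@H]1C(=C)COCc3ccc(OC)cc3 | intermediate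
9 | epoxy C5,C6-diol, C5 hydroxyl trans to the C6 hydroxyl | COC1(OC)[C@H]2O[C@@]2(C)[C@H](O)[C@@H](O)[C@@H]1C(=C)COCc3ccc(OC)cc3 | intermediate
10 | all-trans C3-vinyl C4,C5,C6-triol dimethyl ketal (C4 bears methyl and hydroxyl) | COC1(OC)[C@H](C=C)[C@@](C)(O)[C@H](O)[C@@H](O)[C@@H]1C(=C)COCc2ccc(OC)cc2 | intermediate
11 | 4,5,6-tris(triethylsilyl) ether of 10 | COC1(OC)[C@H](C=C)[C@@](C)(O[Si](CC)(CC)CC)[C@H](O[Si](CC)(CC)CC)[C@@H](O[Si](CC)(CC)CC)[C@@H]1C(=C)COCc2ccc(OC)cc2 | intermediate
12 | C8 ketone derived from 11 | O=C1[C@H](C=C)[C@@](C)(O[Si](CC)(CC)CC)[C@H](O[Si](CC)(CC)CC)[C@@H](O[Si](CC)(CC)CC)[C@@H]1C(=C)COCc2ccc(OC)cc2 | intermediate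
13 | (Z)-1-ethoxyprop-1-ene | C/C=C\OCC | starting material
14 | [(Z)-1-ethoxyprop-1-en-1-yl]lithium (not isolated) | C/C=C(\OCC)[Li] | intermediate
15 | C8 tertiary carbinol: equatorial (Z)-1-ethoxyprop-1-enyl group trans to the C3 vinyl group, axial hydroxyl | CCO/C(=C\C)[C@@]1(O)[C@H](C=C)[C@@](C)(O[Si](CC)(CC)CC)[C@H](O[Si](CC)(CC)CC)[C@@H](O[Si](CC)(CC)CC)[C@@H]1C(=C)COCc2ccc(OC)cc2 | intermediate
16 | angelic acid, (2Z)-2-methylbut-2-enoic acid | C/C=C(/C)C(=O)O | starting material
17 | angelic 2,4,6-trichlorobenzoic anhydride | C/C=C(/C)C(=O)OC(=O)c1c(Cl)cc(Cl)cc1Cl | intermediate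
18 | potassium (2E,8E)-enolate of the ten-membered ring, O–C8=C9–OEt (not isolated) | C[C@H]1C/C=C/[C@@](C)(O[Si](CC)(CC)CC)[C@H](O[Si](CC)(CC)CC)[C@@H](O[Si](CC)(CC)CC)[C@H](C(=C)COCc2ccc(OC)cc2)/C([O-])=C1\OCC.[K+] | intermediate
19 | (2E,8E)-8-angeloyloxy-9-ethoxy-4,10-dimethyl-4,5,6-tris(triethylsilyloxy)-7-{3-[(4-methoxybenzyl)oxy]prop-1-en-2-yl}cyclodeca-2,8-diene (target numbering; C4–C7 and C10 as in the target) | C[C@H]1C/C=C/[C@@](C)(O[Si](CC)(CC)CC)[C@H](O[Si](CC)(CC)CC)[C@@H](O[Si](CC)(CC)CC)[C@H](C(=C)COCc2ccc(OC)cc2)/C(OC(=O)/C(C)=C\C)=C1\OCC | intermediate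
20 | (8S)-8-angeloyloxy-9-ketone with E-C2=C3, O4–O6 triethylsilyl and O12 PMB (not isolated) | C[C@H]1C/C=C/[C@@](C)(O[Si](CC)(CC)CC)[C@H](O[Si](CC)(CC)CC)[C@@H](O[Si](CC)(CC)CC)[C@H](C(=C)COCc2ccc(OC)cc2)[C@H](OC(=O)/C(C)=C\C)C1=O | intermediate
21 | 8-angeloyloxy-9-oxo-4,5,6-triol with E-C2=C3 and O12 PMB | C[C@H]1C/C=C/[C@@](C)(O)[C@H](O)[C@@H](O)[C@H](C(=C)COCc2ccc(OC)cc2)[C@H](OC(=O)/C(C)=C\C)C1=O | intermediate
22 | (2S,3R)-2,3-epoxide of 21 | C[C@H]1C[C@@H]2O[C@H]2[C@@](C)(O)[C@H](O)[C@@H](O)[C@H](C(=C)COCc2ccc(OC)cc2)[C@H](OC(=O)/C(C)=C\C)C1=O | intermediate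
23 | epoxy 4,5,6,12-tetraol (22 without the PMB group) | C[C@H]1C[C@@H]2O[C@H]2[C@@](C)(O)[C@H](O)[C@@H](O)[C@H](C(=C)CO)[C@H](OC(=O)/C(C)=C\C)C1=O | intermediate
24 | 5-O-desangeloyl target: 8-angeloyloxy-2,3-epoxy-4,5-dihydroxy-9-oxo α-methylene 12,6-lactone | C=C1C(=O)O[C@H]2[C@H]1[C@H](OC(=O)/C(C)=C\C)C(=O)[C@@H](C)C[C@@H]1O[C@H]1[C@@](C)(O)[C@@H]2O | intermediate
25 | CNP0320279.1, (2S,3R,4R,5R,6S,7S,8S,10S)-5,8-bis(angeloyloxy)-2,3-epoxy-4-hydroxy-4,10-dimethyl-9-oxo ten-membered ring with the α-methylene 12,6-lactone | C=C1C(=O)O[C@H]2[C@H]1[C@H](OC(=O)/C(C)=C\C)C(=O)[C@@H](C)C[C@@H]1O[C@H]1[C@@](C)(O)[C@@H]2OC(=O)/C(C)=C\C | target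

Total step count: 18. Longest linear sequence: 16 steps (3 → 4 → 5 → 6 → 7 → 8 → 9 → 10 → 11 → 12 → 15 → 19 → 21 → 22 → 23 → 24 → 25, that is steps 2–11 and 13–18; the branches from 1, 13 and 16 join at steps 4, 11 and 13).

Steps most likely to fail

Step 13. The hindered potassium enolate 18 may be acylated slowly, partly on carbon, or the angelate may isomerise to the tiglate before transfer; a share of the alkoxide may also rearrange through the C7 alkenyl group. The fallback separates rearrangement and esterification, so that the enolate is caught at once by a small electrophile and isomeric ring-enlarged material can be removed at a stable stage. It sets out from 15: the rearrangement is run as before and the enolate is quenched at −78 °C with allyl chloroformate, a small hard electrophile that acylates enolates on oxygen, to give the enol allyl carbonate F1. Hydrolysis of the enol ether (aq. (CO2H)2, THF, 0 °C) should give the α-(allyloxycarbonyloxy) ketone F2. Pd(PPh3)4 with HCO2NH4 removes the allyl carbonate under neutral conditions to give the acyloin F3, which is esterified with 17 under the conditions of step 18 at rt → 50 °C. The route is rejoined at 20.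

Step 14. Protonation of the enol ether may occur from the inner face, or the C9 oxocarbenium ion may be captured by the neighbouring ester carbonyl and scramble the acyl group, so that C8 is obtained with the wrong configuration. The fallback sets C8 by SN2 inversion instead of by the protonation face. It sets out from 15 and passes through the enol allyl carbonate F1 as above; hydrolysis then gives the C8-epimeric carbonate F4 and deallylation the 8-epi acyloin F5. Mitsunobu esterification of F5 with 16 (PPh3, DIAD, toluene, 0 °C), a displacement at the carbonyl-activated C8 with inversion, should give 20, where the route is rejoined.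

Step 8. Attack of the vinyl copper reagent at C3, which is flanked by the ketal carbon and the fully substituted epoxide carbon, may be too slow, and the magnesium alkoxides may instead promote opening at C4 or a semipinacol shift. The fallback uses a slim sp-carbon nucleophile on a Lewis-acidic metal and makes the alkene afterwards. It sets out from 9: Et2AlC≡CSiMe3 (from Me3SiC≡CH, n-BuLi and Et2AlCl) in toluene at 0 °C should open the epoxide anti at C3 to the alkynyl triol F6. K2CO3 in MeOH gives the terminal alkyne F7, and semihydrogenation over Lindlar catalyst (Pd/CaCO3 poisoned with lead, quinoline, H2) gives 10, where the route is rejoined.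

Further compounds
F1 | step 13 | (2E,8E)-enol allyl carbonate: analogue of 19 with OC(=O)OCH2CH=CH2 on C8 | C[C@H]1C/C=C/[C@@](C)(O[Si](CC)(CC)CC)[C@H](O[Si](CC)(CC)CC)[C@@H](O[Si](CC)(CC)CC)[C@H](C(=C)COCc2ccc(OC)cc2)/C(OC(=O)OCC=C)=C1\OCC
F2 | step 13 | (8S)-8-(allyloxycarbonyloxy)-9-ketone, O4–O6 triethylsilyl, O12 PMB | C[C@H]1C/C=C/[C@@](C)(O[Si](CC)(CC)CC)[C@H](O[Si](CC)(CC)CC)[C@@H](O[Si](CC)(CC)CC)[C@H](C(=C)COCc2ccc(OC)cc2)[C@H](OC(=O)OCC=C)C1=O
F3 | step 13 | (8S)-8-hydroxy-9-ketone, O4–O6 triethylsilyl, O12 PMB | C[C@H]1C/C=C/[C@@](C)(O[Si](CC)(CC)CC)[C@H](O[Si](CC)(CC)CC)[C@@H](O[Si](CC)(CC)CC)[C@H](C(=C)COCc2ccc(OC)cc2)[C@H](O)C1=O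
F4 | step 14 | (8R)-8-(allyloxycarbonyloxy)-9-ketone, the C8 epimer of F2 | C[C@H]1C/C=C/[C@@](C)(O[Si](CC)(CC)CC)[C@H](O[Si](CC)(CC)CC)[C@@H](O[Si](CC)(CC)CC)[C@H](C(=C)COCc2ccc(OC)cc2)[C@@H](OC(=O)OCC=C)C1=O
F5 | step 14 | (8R)-8-hydroxy-9-ketone, the C8 epimer of F3 | C[C@H]1C/C=C/[C@@](C)(O[Si](CC)(CC)CC)[C@H](O[Si](CC)(CC)CC)[C@@H](O[Si](CC)(CC)CC)[C@H](C(=C)COCc2ccc(OC)cc2)[C@@H](O)C1=O
F6 | step 8 | C3-(trimethylsilylethynyl) analogue of triol 10 | COC1(OC)[C@H](C#C[Si](C)(C)C)[C@@](C)(O)[C@H](O)[C@@H](O)[C@@H]1C(=C)COCc2ccc(OC)cc2
F7 | step 8 | C3-ethynyl analogue of triol 10 | COC1(OC)[C@H](C#C)[C@@](C)(O)[C@H](O)[C@@H](O)[C@@H]1C(=C)COCc2ccc(OC)cc2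
A1 | direct plan | methyl (3R,4S,5R,6S,8E,10R)-3-formyl-5-[(4-methoxybenzyl)oxy]-6,10-dimethyl-11-oxo-4,10-bis(triethylsilyloxy)undec-8-enoate | O=C[C@H](CC(=O)OC)[C@H](O[Si](CC)(CC)CC)[C@H](OCc1ccc(OC)cc1)[C@@H](C)C/C=C/[C@@](C)(O[Si](CC)(CC)CC)C=O
A2 | direct plan | trans-fused ten-membered hydroxy γ-lactone with free C5 hydroxyl, O4 and O8 triethylsilyl, O9 PMB and E-C2=C3 | C1C(=O)O[C@H]2[C@H]1[C@H](O[Si](CC)(CC)CC)[C@H](OCc3ccc(OC)cc3)[C@@H](C)C/C=C/[C@@](C)(O[Si](CC)(CC)CC)[C@@H]2O
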